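**Plan**

1. First cut: the C2–C3 bond of the ring (C1 = ketone beside the carbinol, C2 = acyl-bearing carbon, C3 = enol carbon, C6 = carbinol). The C6 oxygen is γ to the C3 carbonyl carbon (O–C6–C5–C4–C3), so C3 can be re-attached to that oxygen. The carbocycle then becomes the five-membered lactone ring O–C3–C4–C5–C6 of 12, with C1 and C2 as a 1,3-diketone side chain on C6.
2. Second cut: C1–C2 (Claisen acylation), giving lactone acid chloride 9 and methyl ketone 7. Third cut: the diene σ-bond (Suzuki–Miyaura), giving vinyl iodide 4 and alkenylboronate 6.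
3. Forward: the chain is built first (1-methylcycloheptene to keto aldehyde to vinyl iodide; 1-decyne to boronate; coupling). It is then joined to the lactone, and last the lactone ring is expanded to the six-membered carbocycle by transannular C-acyl transfer.
4. Stereochemistry: the one stereocenter comes from (R)-5-oxotetrahydrofuran-2-carboxylic acid 8, and no bond to it is broken anywhere. The (E,E)-diene comes from an E-selective Takai olefination and a syn-hydroboration, joined with retention.

Key step: step 7

Assumption: the target is drawn as one enol tautomer of a 2-acylcyclohexane-1,3-dione; the tautomers interconvert freely, so the route aims at the compound. Acid 8 (D-glutamic acid series) is taken as commercially available.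

**Step 1**
Reactants: 1 1-methylcyclohept-1-ene
Product: 3 7-oxooctanal, via ozonide 2 (not isolated)
Conditions: O3, CH2Cl2, −78 °C; then PPh3, −78 °C → rt
Reagents that add atoms: ozone [O-][O+]=O
Why: Ozonolysis (Criegee mechanism) of the trisubstituted ring alkene and reduction of the ozonide should free the ketone at the methyl-bearing carbon and the aldehyde at the CH carbon; no stereocenter is formed.

**Step 2**
Reactants: 3 7-oxooctanal
Product: 4 (8E)-9-iodonon-8-en-2-one
Conditions: CrCl2 (6 equiv), CHI3 (2 equiv), THF/1,4-dioxane, 0 °C → rt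
Reagents that add atoms: iodoform IC(I)I
Why: Takai olefination, in which the gem-dichromium species from iodoform adds to the aldehyde far faster than to the ketone and eliminates to give mainly the (E)-vinyl iodide.

**Step 3**
Reactants: 5 dec-1-yne
Product: 6 2-[(1E)-dec-1-en-1-yl]-4,4,5,5-tetramethyl-1,3,2-dioxaborolane
Conditions: pinacolborane (1.1 equiv), Cp2Zr(H)Cl (5 mol %), Et3N (10 mol %), neat, 60 °C
Reagents that add atoms: pinacolborane B1OC(C)(C)C(C)(C)O1
Why: Zirconocene-catalysed syn-hydroboration of the terminal alkyne should place boron on the terminal carbon and give the (E)-alkenylboronate.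

**Step 4**
Reactants: 4 (8E)-9-iodonon-8-en-2-one; 6 2-[(1E)-dec-1-en-1-yl]-4,4,5,5-tetramethyl-1,3,2-dioxaborolane
Product: 7 (8E,10E)-nonadeca-8,10-dien-2-one
Conditions: Pd(PPh3)4 (5 mol %), aq. K3PO4, THF, 50 °C, degassed
Reagents that add atoms: none
Why: Suzuki–Miyaura coupling of an alkenyl iodide with an alkenylboronate runs with retention at both sp2 carbons, so the (8E,10E)-diene follows from 4 and 6, and the phosphate base leaves the methyl ketone alone.

**Step 5**
Reactants: 8 (2R)-5-oxooxolane-2-carboxylic acid
Product: 9 (2R)-5-oxooxolane-2-carbonyl chloride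
Conditions: (COCl)2 (1.2 equiv), DMF (cat.), CH2Cl2, 0 °C → rt; concentrate
Reagents that add atoms: oxalyl chloride ClC(=O)C(=O)Cl
Why: Acid chloride formation through the Vilsmeier-type chloroiminium salt is base-free, so the lactone and the α-stereocenter should be untouched.

**Step 6**
Reactants: 7 (8E,10E)-nonadeca-8,10-dien-2-one; 9 (2R)-5-oxooxolane-2-carbonyl chloride
Product: 12 (5R)-5-[(9E,11E)-3-oxoicosa-9,11-dienoyl]oxolan-2-one, via lithium enolate 10 (not isolated), via lithium diketonate 11 (not isolated)
Conditions: 7 (2.0 equiv), LDA (2.0 equiv), THF, −78 °C; then 9 (1.0 equiv), −78 °C; AcOH, −78 °C → rt; surplus 7 recovered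
Reagents that add atoms: none
Why: Claisen-type C-acylation of the kinetic methyl-side lithium enolate by the acid chloride, in which the second equivalent of enolate takes up the more acidic 1,3-diketone as its chelate 11 and so guards it against a second acylation, while the stereocenter of 9 is not involved and the cold acidic quench keeps the diketonate from reacting with the lactone too early.

**Step 7**
Reactants: 12 (5R)-5-[(9E,11E)-3-oxoicosa-9,11-dienoyl]oxolan-2-one
Product: 15 (6R)-3,6-dihydroxy-2-[(7E,9E)-octadeca-7,9-dienoyl]cyclohex-2-en-1-one, via potassium diketonate 13 (not isolated), via potassium triketonate 14 (not isolated)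
Conditions: t-BuOK (1.0 equiv), THF (0.02 M), 0 °C → rt; then 1 M HCl, 0 °C
Reagents that add atoms: none
Why: Proposed new method: one equivalent of tert-butoxide turns the 1,3-diketone into diketonate 13, whose central carbon adds to the lactone carbonyl on the ring face that carries the side chain (6-(enolexo)-exo-trig) to give a 7-oxabicyclo[2.2.1]heptane alkoxide, and this tetrahedral intermediate collapses by cleavage of the former lactone C–O bond, so that the five-membered lactone becomes the six-membered carbocycle and the ring oxygen becomes the C6 alkoxide. The alkoxide is at once protonated by the new 2-acyl-1,3-dione, which is far more acidic than the starting diketone, and this proton transfer to the non-basic triketonate 14 should make the sequence irreversible. The closest known reaction types are the Dieckmann cyclization of δ-keto esters and 5,7-dioxo esters to cyclohexane-1,3-diones, the base-induced rearrangement of enol lactones to cyclic 1,3-diketones, and 1,3-acyl migrations across five-membered rings such as the γ- to δ-translactonization, which pass through a tetrahedral intermediate of the same bicyclic shape; new is the carbon nucleophile in such a transannular acyl transfer. No stereocenter is formed: C6 of 15 is C5 of the lactone, none of its four bonds is broken, and the configuration of 8 is kept. The step needs C-acylation through the six-membered transition state in preference to epimerization at the oxygen-bearing carbon and to intermolecular Claisen condensation; the tether secures the first (only the central carbon reaches the carbonyl through a six-membered ring, attack by a diketonate oxygen would need an eight-membered ring), and a single equivalent of a non-nucleophilic base at high dilution should secure the others, because neither 13 nor 14 is basic enough to remove the proton at the oxygen-bearing carbon.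

**Compound list**

1 | 1-methylcyclohept-1-ene | CC1=CCCCCC1 | starting material
2 | 1-methyl-8,9,10-trioxabicyclo[5.2.1]decane (ozonide of 1, racemic) | CC12CCCCCC(OO1)O2 | intermediate
3 | 7-oxooctanal | CC(=O)CCCCCC=O | intermediate
4 | (8E)-9-iodonon-8-en-2-one | CC(=O)CCCCC/C=C/I | intermediate
5 | dec-1-yne | CCCCCCCCC#C | starting material
6 | 2-[(1E)-dec-1-en-1-yl]-4,4,5,5-tetramethyl-1,3,2-dioxaborolane | CCCCCCCC/C=C/B1OC(C)(C)C(C)(C)O1 | intermediate
7 | (8E,10E)-nonadeca-8,10-dien-2-one | CCCCCCCC/C=C/C=C/CCCCCC(C)=O | intermediate
8 | (2R)-5-oxooxolane-2-carboxylic acid [(R)-5-oxotetrahydrofuran-2-carboxylic acid] | OC(=O)[C@H]1CCC(=O)O1 | starting material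
9 | (2R)-5-oxooxolane-2-carbonyl chloride | ClC(=O)[C@H]1CCC(=O)O1 | intermediate
10 | lithium (8E,10E)-nonadeca-1,8,10-trien-2-olate (kinetic enolate of 7) | C=C([O-])CCCCC/C=C/C=C/CCCCCCCC.[Li+] | intermediate
11 | lithium (Z)-enolate of 12 (chelated diketonate) | CCCCCCCC/C=C/C=C/CCCCCC(=O)/C=C(\[O-])[C@H]1CCC(=O)O1.[Li+] | intermediate
12 | (5R)-5-[(9E,11E)-3-oxoicosa-9,11-dienoyl]oxolan-2-one | CCCCCCCC/C=C/C=C/CCCCCC(=O)CC(=O)[C@H]1CCC(=O)O1 | intermediate
13 | potassium (Z)-enolate of 12 (diketonate) | CCCCCCCC/C=C/C=C/CCCCCC(=O)/C=C(\[O-])[C@H]1CCC(=O)O1.[K+] | intermediate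
14 | potassium (4R)-4-hydroxy-2-[(7E,9E)-octadeca-7,9-dienoyl]-3-oxocyclohex-1-en-1-olate | CCCCCCCC/C=C/C=C/CCCCCC(=O)C1=C([O-])CC[C@@H](O)C1=O.[K+] | intermediate
15 | (6R)-3,6-dihydroxy-2-[(7E,9E)-octadeca-7,9-dienoyl]cyclohex-2-en-1-one (CNP0169831.1) | CCCCCCCC/C=C/C=C/CCCCCC(=O)C1=C(O)CC[C@@H](O)C1=O | target

**Step count and risks**

Total step count: 7. Longest linear sequence: 5 (steps 1, 2, 4, 6, 7).

Steps most likely to fail:

Step 7. The transannular C-acyl transfer may be too slow, because its transition state takes on part of the strain of the oxanorbornane-type intermediate. The diketonate would then persist and, on forcing, epimerize at the oxygen-bearing carbon or condense intermolecularly. The fallback uses known chemistry without a lactone or a ring expansion; it sets out from 7 and 8 and comes back at 15. Acid 8 is opened and esterified with HCl in methanol to dimethyl (2R)-2-hydroxypentanedioate F1, which is silylated (TBSCl, imidazole, DMF) to dimethyl (2R)-2-[(tert-butyldimethylsilyl)oxy]pentanedioate F2. Lithium enolate 10 (from 7, LDA, THF, −78 °C) is acylated by F2 in a Claisen condensation at either ester group. This gives methyl (4R,13E,15E)-4-[(tert-butyldimethylsilyl)oxy]-5,7-dioxotetracosa-13,15-dienoate F3 or its regioisomer methyl (2R,13E,15E)-2-[(tert-butyldimethylsilyl)oxy]-5,7-dioxotetracosa-13,15-dienoate F4. Both are 5,7-dioxo esters, and with t-BuOK in THF both should close in an ordinary Dieckmann condensation to the same silyl ether, (6R)-6-[(tert-butyldimethylsilyl)oxy]-3-hydroxy-2-[(7E,9E)-octadeca-7,9-dienoyl]cyclohex-2-en-1-one F5, so the regiochemistry of the first acylation does not matter. Aqueous HF in acetonitrile then removes the silyl group and gives 15.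

Step 6. The basic enolate may convert the acid chloride into a ketene and so erode the configuration, or the diketonate may be acylated a second time on oxygen or carbon. The fallback is an aldol addition followed by oxidation; it sets out from 9 and 7 and comes back at 12. Rosenmund reduction of 9 (H2, Pd/BaSO4, 2,6-lutidine, THF) gives (2R)-5-oxooxolane-2-carbaldehyde F6, which is used crude. Addition of lithium enolate 10 at −78 °C gives (5R)-5-[(9E,11E)-1-hydroxy-3-oxoicosa-9,11-dien-1-yl]oxolan-2-one F7 as a mixture of carbinol epimers. Dess–Martin periodinane in CH2Cl2 oxidizes both epimers to 12, so the mixture converges.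

Step 2. The iodo-olefination may give poor E/Z selectivity, and the Z-iodide would pass through the stereospecific coupling into a diene isomer that is hard to remove. The fallback reverses the roles of the coupling partners; it sets out from 3 and 5 and comes back at 7. The boron variant of the Takai olefination (Cl2CHBpin, CrCl2, LiI, THF), which has a stronger inherent E preference, converts 3 into (8E)-9-(4,4,5,5-tetramethyl-1,3,2-dioxaborolan-2-yl)non-8-en-2-one F8. Hydrozirconation of 5 with Cp2Zr(H)Cl and iodinolysis with I2 gives (1E)-1-iododec-1-ene F9 by syn addition and retention. Suzuki–Miyaura coupling of F8 and F9 (Pd(PPh3)4, aq. K3PO4, THF) then gives 7.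

**Further compounds**

F1 | step 7 | dimethyl (2R)-2-hydroxypentanedioate | COC(=O)[C@H](O)CCC(=O)OC
F2 | step 7 | dimethyl (2R)-2-[(tert-butyldimethylsilyl)oxy]pentanedioate | COC(=O)[C@H](O[Si](C)(C)C(C)(C)C)CCC(=O)OC
F3 | step 7 | methyl (4R,13E,15E)-4-[(tert-butyldimethylsilyl)oxy]-5,7-dioxotetracosa-13,15-dienoate | CCCCCCCC/C=C/C=C/CCCCCC(=O)CC(=O)[C@H](O[Si](C)(C)C(C)(C)C)CCC(=O)OC
F4 | step 7 | methyl (2R,13E,15E)-2-[(tert-butyldimethylsilyl)oxy]-5,7-dioxotetracosa-13,15-dienoate | CCCCCCCC/C=C/C=C/CCCCCC(=O)CC(=O)CC[C@@H](O[Si](C)(C)C(C)(C)C)C(=O)OC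
F5 | step 7 | (6R)-6-[(tert-butyldimethylsilyl)oxy]-3-hydroxy-2-[(7E,9E)-octadeca-7,9-dienoyl]cyclohex-2-en-1-one | CCCCCCCC/C=C/C=C/CCCCCC(=O)C1=C(O)CC[C@@H](O[Si](C)(C)C(C)(C)C)C1=O
F6 | step 6 | (2R)-5-oxooxolane-2-carbaldehyde | O=C[C@H]1CCC(=O)O1
F7 | step 6 | (5R)-5-[(9E,11E)-1-hydroxy-3-oxoicosa-9,11-dien-1-yl]oxolan-2-one (both carbinol epimers) | CCCCCCCC/C=C/C=C/CCCCCC(=O)CC(O)[C@H]1CCC(=O)O1
F8 | step 2 | (8E)-9-(4,4,5,5-tetramethyl-1,3,2-dioxaborolan-2-yl)non-8-en-2-one | CC(=O)CCCCC/C=C/B1OC(C)(C)C(C)(C)O1
F9 | step 2 | (1E)-1-iododec-1-ene | CCCCCCCC/C=C/I
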